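I started from amounts: what each flask was charged with, and what the cedar readings showed over time.

| flask | substrate | remark | time |
|---|---|---|---|
| cedar | 0.20 M | run made earlier |  |
| red | 0.40 M |  | 6.0 min |
| ochre | 0.60 M |  | 6.0 min |
| teal | 1.0 M |  | 6.0 min |
| amber | 1.5 M |  | 6.0 min |
| grey | 2.0 M |  | 6.0 min |

cedar run (percent of the substrate charged)

| time / min | target / % | side product / % |
|---|---|---|
| 0.417 | 58 | 2 |
| 1.33 | 91 | 5 |
| 2.00 | 95 | 5 |
| 3.00 | 95 | 2 |
| 5.00 | 100 | 0 |
| 6.00 | 96 | 4 |

(each reading ± 2 percentage points)

- percentages count the substrate that a species holds: one side product counts as two
- "hardly changes" means that all values lie within two and a half points (for a concentration: within two and a half percent of the largest)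

- share of target in all that became target or side product for red, ochre, teal, amber, grey, in this order
- how that number moves from the first to the last of them (rises all the way / falls all the way / rises, then falls / hardly changes / falls, then rises)

At 0.417 min the cedar readings put 60.0% of the charge in target and side product, so I took 40.0% to be still substrate. Taken as first order, that gave a rate constant k of 2.20 min⁻¹ and a half-life of 0.315 min. The 6.0 min of the new flasks is then 19.0 half-lives, so, if that order held at higher charges, I could treat them as finished. From 2.00 min on, the cedar side readings averaged 2.75%. A side product holds two substrate units, so I assumed that its share grows in proportion to the charge. This gave a target share, or selectivity, of 94.5% in red and 72.5% in grey.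

The weak link was that average, since its scatter of 1 percentage point is about a third of it. But the substrate balance offers a second reading. By my k about 1.23% of the cedar charge was left as substrate at 2.00 min, which I neglected, so I took target and side product to make up the cedar charge from then on. The cedar target readings from then on averaged 96.5%, which leaves 3.50% for the side product. Pooling both figures gave 3.12%, with a scatter of 0.71 points. Dividing by the cedar charge gave b, the side share per molar of charge, as 0.156 L mol⁻¹. I committed to a target share of 93.8% in red and 68.8% in grey.

The forecast gave 94.3%, 91.7%, 87.1%, 82.1% and 77.8%, which falls all the way, assuming that the side product “forms by a second-order path competing with first-order target formation”. My straight line stood lower at grey.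

The flasks gave 91.7%, 88.1%, 82.0%, 75.6% and 70.3%, which falls all the way.

    substrate → target (k = 0.0330 s⁻¹)
    substrate + target → side product (k = 0.00770 L mol⁻¹ s⁻¹)

At grey the forecast stood 7.5 points above the flask. The red flask held 8.32% side product at 6.00 min and 8.32% at 60.0 min. For red, b gives 6.25% against that 8.32%. For grey, b gives 31.2% against the 29.7% of side product that flask held.

The earlier runs and the new flask come from a simulation with constants of no real substance; scatter was added.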